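How much faster does the flask make target, at a fixed conversion of its substrate, when its free catalyst is charged twice over or at 500 µM?

all flasks: substrate 0.050 M

|  | reagent | free catalyst | remark |
|---|---|---|---|
| ochre | 0.075 M | 70 µM | run made earlier |
| green | 0.075 M | 110 µM | run made earlier |
| flask | 0.0750 M | 50 µM |  |

- ochre (time / h: target / %): 0.667: 1.6; 1.33: 0.2; 2.00: 1.4; 2.50: 2.6; 3.00: 2.7; 4.00: 5.3
- green (time / h: target / %): 0.333: 0; 0.500: 0; 0.833: 0.9; 1.33: 0.8; 2.50: 3.5; 4.00: 13.0

(each reading ± 0.5 percentage points)

1. factor on the rate of making target when 5.0% of the substrate are converted if free catalyst is charged twice over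
2. factor on the rate when 5.0% of the substrate are converted if free catalyst is charged at 500 µM instead

- the numbers in the tables scatter with a standard deviation of 0.5 percentage points
- what has left substrate counts as converted, also if it is not yet product

Two times carry my answer: the ochre run reaches 5.3% of target at 4.00 h, and the green run reaches the same level at 2.78 h, read on a straight line between its last two readings. For the zero of my scale I take catalyst whose portions work independently: the time to a level would then shrink in step with the charge, whose ratio between the green and ochre runs is 1.57. The ratio of the two times is 1.44, smaller than that. The logarithm of the time ratio over the logarithm of the charge ratio comes to 0.802; I call this the catalyst exponent, which is one at the zero of the scale. It is a reading and carries the scatter of the readings. If the rate at fixed conversion goes as the charge to this power, I expect a factor of 1.74 on doubling the flask's charge and 6.33 at 500 µM.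

The forecast gives 1.9 (1.5 to 2.4) on doubling and 8.5 (4 to 13) at 500 µM, taking the two runs as what one expects “if the whole time axis scales with catalyst”. Both its central values are higher than mine.

The simulation gives 1.60 on doubling and 5.52 at 500 µM, from these steps:

    free catalyst + open intermediate ⇌ catalyst intermediate (K = 320 M⁻¹, k = 770 M⁻¹ min⁻¹)
    substrate + free catalyst ⇌ free catalyst + open intermediate (K = 1.80, k = 130 M⁻¹ min⁻¹)
    2 reagent → homo dimer (k = 0.0820 M⁻¹ min⁻¹)
    reagent + free catalyst ⇌ idle complex, settled at all times (K = 350 M⁻¹)
    reagent + catalyst intermediate → free catalyst + target (k = 450 M⁻¹ min⁻¹)

The flask reaches 5.0% conversion at 2.11 h; at 2.50 h it holds 88.8% of its catalyst as idle complex, an off-cycle form, and 9.75% as free catalyst. For the flask charged at 500 µM, the exponent of 0.802 read from the two runs gives 6.33 and the simulation gives 5.52.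

The numbers in the tables come from a simulation with made-up constants, noise included.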